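**Assumption:** the SMILES has no stereocentre and no stereogenic double bond. The target is therefore achiral and needs no enantiocontrol. The sp3 centres that appear on the way are racemic and are erased on aromatisation.

## Retrosynthetic overview
- The furan is the only ring that is built, and it is closed last. The C2–O bond comes from cyclodehydration of a masked 2,3-diaryl-3-oxopropanal (dimethyl acetal, both phenols as MOM ethers).
- Key bond C3–C3a: the α-carbon of the aryl ketone is made electrophilic as an α-(λ3-iodanyl) ketone, an enolonium equivalent. The ipso carbon of ring B captures it in a 1,2-aryl shift. The former β-carbon becomes the formyl carbon at the correct oxidation level, so the precursor is an (E)-chalcone.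
- The chalcone comes from a Claisen–Schmidt condensation of acetovanillone with 5-(3-hydroxypropyl)-o-vanillin, both MOM-capped in the same flask.
- The salicylaldehyde comes from ortho-formylation of dihydroconiferyl alcohol. Both benzene rings are purchased.

## Route

**Step 1**
Reactants: 1 4-(3-hydroxypropyl)-2-methoxyphenol (dihydroconiferyl alcohol)
Product: 2 2-hydroxy-5-(3-hydroxypropyl)-3-methoxybenzaldehyde
Conditions: MgCl2 (2.5 equiv), Et3N (5 equiv), (CH2O)n (7 equiv), MeCN, reflux, 4–6 h; 1 M HCl work-up
Reagents that add atoms: paraformaldehyde (reacts as formaldehyde), C=O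
Why: Casnati–Skattebøl ortho-formylation, in which the magnesium phenoxide delivers formaldehyde to the only free ortho carbon, a second formaldehyde oxidises the benzylic alkoxide by Oppenauer-type hydride transfer, and the aliphatic OH is only reversibly hemiformylated and returns on acidic work-up; no stereocentre is formed.

**Step 2**
Reactants: 2 2-hydroxy-5-(3-hydroxypropyl)-3-methoxybenzaldehyde; 3 1-(4-hydroxy-3-methoxyphenyl)ethan-1-one (acetovanillone)
Product: 6 (E)-3-[5-(3-hydroxypropyl)-3-methoxy-2-(methoxymethoxy)phenyl]-1-[3-methoxy-4-(methoxymethoxy)phenyl]prop-2-en-1-one, via MOM-protected aldehyde 4 (not isolated), via MOM-protected acetovanillone 5 (not isolated)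
Conditions: 2 + 3 (1:1), K2CO3 (3 equiv), MOMCl (2.3 equiv), DMF, 0 °C to rt, 3 h; then EtOH, aq. KOH (3 equiv), rt, 16 h
Reagents that add atoms: chloromethyl methyl ether (MOMCl), COCCl
Why: Williamson-type O-alkylation caps only the two acidic phenols (any aliphatic MOM ether would fall off in step 4), which removes the phenoxide deactivation of both partners, so the Claisen–Schmidt aldol condensation then runs in the same flask and E1cB dehydration gives the E-enone.

**Step 3 (key step)**
Reactants: 6 (E)-chalcone bis-MOM ether
Product: 8 2-[5-(3-hydroxypropyl)-3-methoxy-2-(methoxymethoxy)phenyl]-3,3-dimethoxy-1-[3-methoxy-4-(methoxymethoxy)phenyl]propan-1-one (racemic), via alpha-iodanyl ketone 7 (not isolated)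
Conditions: PhI(OH)OTs (1.2 equiv), MeOH (0.05 M), 0 °C to rt, dark, 3–8 h; quench aq. NaHCO3/Na2S2O3
Reagents that add atoms: methanol, CO
Why: Oxidative 1,2-aryl migration of a chalcone with a trivalent iodine reagent, in which methanol adds to the β-carbon while the α-carbon binds iodine to give 7, whose normally nucleophilic α-carbon is now electrophilic and is attacked by the normally nucleophilic ipso carbon of the ortho-alkoxy-activated ring B (phenonium shift, PhI leaves), and methanol traps the resulting oxocarbenium ion as the acetal; the new stereocentre is racemic and is erased in step 4.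

**Step 4**
Reactants: 8 rearranged keto acetal
Product: 10 2-(4-hydroxy-3-methoxyphenyl)-5-(3-hydroxypropyl)-7-methoxy-1-benzofuran-3-carbaldehyde, via cyclic acetal 9 (not isolated)
Conditions: p-toluenesulfonic acid monohydrate (p-TsOH·H2O, 0.2 equiv), MeOH, rt to 40 °C; evaporate volatiles; p-TsOH·H2O (1 equiv), (CF3)2CHOH, rt to 40 °C; aq. NaHCO3
Reagents that add atoms: water, O
Why: Acid-catalysed transacetalisation strips both aryl MOM groups as volatile dimethoxymethane and closes cyclic acetal 9, which reopens in strongly ionising, weakly nucleophilic (CF3)2CHOH so that the phenol condenses with the protonated electron-rich aryl ketone (Paal–Knorr-type cyclodehydration) while water frees the aldehyde, giving the fully conjugated 2-aryl-3-formylbenzofuran and erasing all sp3 centres.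

## Compound list
1 | 4-(3-hydroxypropyl)-2-methoxyphenol (dihydroconiferyl alcohol) | COc1cc(CCCO)ccc1O | starting material
2 | 2-hydroxy-5-(3-hydroxypropyl)-3-methoxybenzaldehyde | COc1cc(CCCO)cc(C=O)c1O | intermediate
3 | 1-(4-hydroxy-3-methoxyphenyl)ethan-1-one (acetovanillone) | CC(=O)c1ccc(O)c(OC)c1 | starting material
4 | 5-(3-hydroxypropyl)-3-methoxy-2-(methoxymethoxy)benzaldehyde | COCOc1c(C=O)cc(CCCO)cc1OC | intermediate (not isolated)
5 | 1-[3-methoxy-4-(methoxymethoxy)phenyl]ethan-1-one | CC(=O)c1ccc(OCOC)c(OC)c1 | intermediate (not isolated)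
6 | (E)-3-[5-(3-hydroxypropyl)-3-methoxy-2-(methoxymethoxy)phenyl]-1-[3-methoxy-4-(methoxymethoxy)phenyl]prop-2-en-1-one | COCOc1ccc(cc1OC)C(=O)/C=C/c1cc(CCCO)cc(OC)c1OCOC | intermediate
7 | α-[phenyl(tosyloxy)-λ3-iodanyl]-β-methoxy ketone (enolonium equivalent, diastereomer mixture, racemic) | COCOc1ccc(cc1OC)C(=O)C(C(OC)c1cc(CCCO)cc(OC)c1OCOC)I(c1ccccc1)OS(=O)(=O)c1ccc(C)cc1 | intermediate (not isolated)
8 | 2-[5-(3-hydroxypropyl)-3-methoxy-2-(methoxymethoxy)phenyl]-3,3-dimethoxy-1-[3-methoxy-4-(methoxymethoxy)phenyl]propan-1-one (racemic) | COCOc1ccc(cc1OC)C(=O)C(C(OC)OC)c1cc(CCCO)cc(OC)c1OCOC | intermediate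
9 | (4-hydroxy-3-methoxyphenyl)[5-(3-hydroxypropyl)-2,7-dimethoxy-2,3-dihydro-1-benzofuran-3-yl]methanone (racemic diastereomer mixture) | COC1Oc2c(OC)cc(CCCO)cc2C1C(=O)c1ccc(O)c(OC)c1 | intermediate (not isolated)
10 | 2-(4-hydroxy-3-methoxyphenyl)-5-(3-hydroxypropyl)-7-methoxy-1-benzofuran-3-carbaldehyde (achiral) | COc1cc(-c2oc3c(OC)cc(CCCO)cc3c2C=O)ccc1O | target

## Count
Total steps: 4. Longest linear sequence: 4 (1 → 2 → 6 → 8 → 10).

## Three steps most likely to fail

**Step 3.**
- Risk: the p-toluenesulfonic acid liberated in methanol may strip a MOM group before the shift, and the freed phenol would then be oxidised by the iodane. The electron-rich rings may also be attacked directly.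
- Loss of the ring B MOM group after the shift does no harm, because it only leads to the cyclic acetal series that converges in step 4.
- Fallback: it sets out from 6 and replaces the aryl shift with an acyl shift.
  - Weitz–Scheffer epoxidation (H2O2, NaOH, MeOH, 0 °C) gives racemic trans-[3-[5-(3-hydroxypropyl)-3-methoxy-2-(methoxymethoxy)phenyl]oxiran-2-yl][3-methoxy-4-(methoxymethoxy)phenyl]methanone F1.
  - BF3·OEt2 in CH2Cl2 at −40 °C opens the epoxide at the benzylic carbon. The aroyl group migrates to that cation, giving 2-[5-(3-hydroxypropyl)-3-methoxy-2-(methoxymethoxy)phenyl]-3-[3-methoxy-4-(methoxymethoxy)phenyl]-3-oxopropanal F2.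
  - In the methanol stage of step 4, F2 loses its MOM groups and closes to the methyl acetal. The fallback comes back to the route at 9.

**Step 4.**
- Risk: cyclic acetal 9 can lose methanol irreversibly to give the isomeric 2-unsubstituted 3-aroylbenzofuran instead of reopening and closing on the ketone.
- Fallback: it sets out from 8 and makes the formyl carbon non-electrophilic before the furan is closed.
  - Propane-1,3-dithiol (3.5 equiv) with BF3·OEt2 in CH2Cl2 (0 °C to rt) converts the dimethyl acetal into a dithiane and cleaves both MOM ethers.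
  - The ketone is then the only electrophile left for the phenol, which gives 4-[3-(1,3-dithian-2-yl)-5-(3-hydroxypropyl)-7-methoxy-1-benzofuran-2-yl]-2-methoxyphenol F3.
  - Alkylative hydrolysis (MeI, CaCO3, MeCN/H2O, 40 °C) unmasks the aldehyde. The fallback comes back to the route at 10.

**Step 1.**
- Risk: chelation of magnesium by the neighbouring methoxy group and the free alcohol may slow the formylation and leave low conversion.
- Fallback: it sets out from 1 and swaps electrophilic formylation for halogenation and metalation.
  - NBS with catalytic diisopropylamine in CH2Cl2 brominates ortho to the phenol, giving 2-bromo-4-(3-hydroxypropyl)-6-methoxyphenol F4.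
  - n-BuLi (3.3 equiv, THF, −78 °C to 0 °C) forms the dianion and then effects Br–Li exchange.
  - A DMF quench with acidic work-up comes back to the route at 2.

## Further compounds
F1 | step 3 | racemic trans-[3-[5-(3-hydroxypropyl)-3-methoxy-2-(methoxymethoxy)phenyl]oxiran-2-yl][3-methoxy-4-(methoxymethoxy)phenyl]methanone (relative configuration drawn) | O=C(c1ccc(OCOC)c(OC)c1)[C@@H]1O[C@H]1c1cc(CCCO)cc(OC)c1OCOC
F2 | step 3 | 2-[5-(3-hydroxypropyl)-3-methoxy-2-(methoxymethoxy)phenyl]-3-[3-methoxy-4-(methoxymethoxy)phenyl]-3-oxopropanal (racemic, enolisable) | O=CC(C(=O)c1ccc(OCOC)c(OC)c1)c1cc(CCCO)cc(OC)c1OCOC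
F3 | step 4 | 4-[3-(1,3-dithian-2-yl)-5-(3-hydroxypropyl)-7-methoxy-1-benzofuran-2-yl]-2-methoxyphenol | COc1cc(-c2oc3c(OC)cc(CCCO)cc3c2C4SCCCS4)ccc1O
F4 | step 1 | 2-bromo-4-(3-hydroxypropyl)-6-methoxyphenol | COc1cc(CCCO)cc(Br)c1O
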